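A small charge of initiator faces a large one of free monomer in the flask and in each earlier run, and the readings level off with free monomer still there.

| flask | free monomer | transfer agent | protic impurity | initiator | stray impurity | remark | time |
|---|---|---|---|---|---|---|---|
| epsilon | 0.20 M | 6 mM | 0.084 M | 0.44 mM | 0.36 mM | run made earlier |  |
| theta | 0.20 M | 6 mM | 0.13 M | 0.44 mM | 0.36 mM | run made earlier |  |
| beta | 0.20 M | 3 mM | 0.060 M | 0.44 mM | 0.36 mM | run made earlier |  |
| flask | 0.20 M | 6.00 mM | 0.0600 M | 0.44 mM | 0.36 mM |  | 10 d |

- epsilon (time / d: monomer in chains / %, free monomer / %): 1.04: 18, 42; 2.08: 21, 40; 3.00: 23, 36; 4.00: 21, 34; 5.00: 25, 34; 6.00: 22, 37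
- theta (time / d: monomer in chains / %, free monomer / %): 1.04: 11, 24; 2.08: 14, 23; 3.00: 14, 20; 4.00: 13, 21; 5.00: 13, 22; 6.00: 15, 22
- beta (time / d: monomer in chains / %, free monomer / %): 0.500: 18, 54; 0.833: 23, 48; 1.67: 36, 35; 3.00: 41, 29; 6.00: 44, 26

(scatter of a reading: 1.5 percentage points)

- the average divides the monomer in chains by the number of chains begun, living and dead together
- reactions considered so far: free monomer + initiator -> living end + monomer in chains; living end + transfer agent -> dead chain; initiator + stray impurity -> spent initiator; protic impurity + free monomer -> quenched substrate; free monomer + living end -> monomer in chains + living end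
- the earlier runs do not show the number of chains; that part of a forecast is a guess

- average number of monomer units in a chain (chains begun, living or dead) at 10 d
- part of the free monomer that has reacted at 10 d

Read the last row of each table first. The two columns add up to about what the protic impurity spares at one free monomer each: beta holds 70.0% against a spared 70.0%, theta 37.0% against 35.0%.

Growth starts from that spared share, S. Transfer agent is charged far above initiator, so a living end dies pseudo-first-order, and its mean life goes as one over the transfer agent charged. Replacing the decaying curve of living ends by its mean, ln(S/end free monomer) should go the same way, and with initiator and stray impurity charged alike, that logarithm times the transfer agent charged should stay constant.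

Beta's last reading gives 2.97 mM. The means of the rows from 4.00 d on give 3.03 mM for epsilon and 2.88 mM for theta. Their mean, 2.96 mM, is the reach R, that constant product.

Taking growth as over by 10 d, our reckoning for the flask keeps 42.7% free monomer, so c is 57.3%. The readings show no chain count, so dp stays a guess. The forecast says c 58% (55% to 60%), 0.74 percentage points above ours, and dp 300 (125 to 710), where “I take the geometric middle”.

    free monomer + initiator → living end + monomer in chains (k = 2.20 M⁻¹ h⁻¹)
    living end + transfer agent → dead chain (kL = 10.0 M⁻¹ h⁻¹)
    initiator + stray impurity → spent initiator (k = 3100 M⁻¹ h⁻¹)
    protic impurity + free monomer → quenched substrate (k = 3.60 M⁻¹ h⁻¹)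
    free monomer + living end → monomer in chains + living end, rate k5*[living end]*[free monomer] (k = 160 M⁻¹ h⁻¹)

The flask gives dp 311 and c 56.2%, with free monomer at 43.8% of its charge at 10.0 d. Its own reach is 2.82 mM, a little below our 2.96 mM. Now take the neighbouring flask, charged with 2.40 mM of transfer agent and otherwise the same. Our reach R puts its free monomer at 20.4%, so c at 79.6%. That neighbour stands at 21.6% free monomer and 48.4% in chains, with c 78.4%.

Readings and results are calculated from invented constants.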